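**Plan**
- Retrosynthesis: the quinone is taken back to a 3-alkyl-5-methoxyphenol (oxidation at the ring carbon between OMe and the side chain). The arene is then cut at two ring bonds: the bond from the ring CH next to the side-chain carbon to the carbon that becomes the C=O flanked by two CH groups, and the bond from the other ring CH to the methoxy-bearing carbon.
- Enabling feature: the two ring oxygens on the C(OMe) carbon and on the CH-flanked carbonyl stand 1,3 to each other, with the alkyl group meta to both. This is the pattern formed when the C(=O)–CH=C(R)–CH2 unit of a 3-alkylcyclobutenone (a strained vinylketene precursor) takes up the two carbons of a siloxyacetylene.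
- Forward: the chain is joined first (epichlorohydrin + decyl Grignard, then acetylide) and the acetate is installed. The alkyne is converted to the cyclobutenone, one thermal cascade builds the six-membered ring, and O-methylation, desilylation and oxidation finish the quinone.
- Helpers: the four-membered ring is consumed in the key step; the triisopropylsilyl group tells the two ring oxygens apart and is removed in step 11.
- Stereochemistry: the single (R) centre comes from (R)-epichlorohydrin; its C–O bond is never broken.

Key step: step 9

Remark: the acetate-bearing carbon of the target is read as (R) (O > CH2–ring > undecyl > H); compounds 1, 2, 5, 8, 11 and 12 are taken as purchased.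

**Route**

Step 1
Reactants: 1 (R)-epichlorohydrin; 2 decylmagnesium bromide
Product: 4 (R)-1,2-epoxytridecane, via (R)-1-chlorotridecan-2-ol 3 (not isolated)
Conditions: CuI (10 mol%), THF, −40 → 0 °C; then NaOH (aq. 5 M) added to the same flask, 25 °C
Reagents that add atoms: none
Why: Copper-catalysed Grignard opening of the epoxide at its CH2 carbon, then Williamson ring closure of the chlorohydrin, shifts the oxirane along the chain without breaking the C–O bond of the stereocentre, so (R)-1 should give (R)-4.

Step 2
Reactants: 4 (R)-1,2-epoxytridecane; 5 lithium acetylide–ethylenediamine complex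
Product: 6 (R)-pentadec-1-yn-4-ol
Conditions: DMSO, 0 → 25 °C; aqueous work-up
Reagents that add atoms: none
Why: SN2 epoxide alkynylation at the terminal CH2 carbon should give the homopropargylic alcohol with the carbinol configuration retained, since its C–O bond is not involved.

Step 3
Reactants: 6 (R)-pentadec-1-yn-4-ol
Product: 7 (R)-pentadec-1-yn-4-yl acetate
Conditions: Ac2O, pyridine, DMAP (cat.), CH2Cl2, 0 → 25 °C
Reagents that add atoms: acetic anhydride, CC(=O)OC(C)=O
Why: DMAP-catalysed acylation installs the acetate of the target early, where it also protects the alcohol, and does not touch the stereocentre.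

Step 4
Reactants: 7 (R)-pentadec-1-yn-4-yl acetate; 8 trichloroacetyl chloride
Product: 9 (R)-1-(4,4-dichloro-3-oxocyclobut-1-en-1-yl)tridecan-2-yl acetate
Conditions: Zn(Cu) couple, Et2O/DME, slow addition of 8, 25–35 °C
Reagents that add atoms: none
Why: Dichloroketene formed by zinc dechlorination of 8 should undergo regioselective ketene–alkyne [2+2] cycloaddition (alkyne CH to the ketene carbonyl carbon) to give the 3-substituted 4,4-dichlorocyclobutenone.

Step 5
Reactants: 9 (R)-1-(4,4-dichloro-3-oxocyclobut-1-en-1-yl)tridecan-2-yl acetate
Product: 10 (R)-1-(3-oxocyclobut-1-en-1-yl)tridecan-2-yl acetate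
Conditions: Zn dust, TMEDA, AcOH, EtOH, 0 → 25 °C
Reagents that add atoms: none
Why: Reductive dechlorination of the α,α-dichloroketone by zinc (zinc enolate formation and protonation) in an amine-buffered acid medium should give the 3-alkylcyclobutenone while sparing the acetate and the sensitive enone.

Step 6
Reactants: 11 tetrahydrofuran; 12 triisopropylsilyl trifluoromethanesulfonate
Product: 14 triisopropyl(vinyloxy)silane, via lithium ethenolate 13 (not isolated)
Conditions: n-BuLi, THF (reactant and solvent), 25 °C, 16 h; then 12, −78 → 0 °C
Reagents that add atoms: none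
Why: α-Lithiation of tetrahydrofuran followed by [3+2] cycloreversion gives ethene and the lithium enolate of acetaldehyde, which the hard silyl triflate should silylate on oxygen (silyl enol ether formation).

Step 7
Reactants: 14 triisopropyl(vinyloxy)silane
Product: 16 (Z)-(2-bromoethenyloxy)triisopropylsilane, via (1,2-dibromoethoxy)triisopropylsilane 15 (not isolated)
Conditions: Br2 (1.0 equiv), CH2Cl2, −78 °C; then Et3N, −78 → 25 °C
Reagents that add atoms: bromine, BrBr
Why: Bromine addition to the enol ether followed by amine-induced dehydrobromination of the α-bromo ether (halogenation–dehydrohalogenation) should give the β-bromo enol ether, expected mainly as the Z isomer, with the bulky silyl group shielding silicon from bromide; either isomer serves in step 8.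

Step 8
Reactants: 16 (Z)-(2-bromoethenyloxy)triisopropylsilane
Product: 18 (ethynyloxy)triisopropylsilane, via lithium siloxyacetylide 17 (not isolated)
Conditions: LiN(i-Pr)2 (2.2 equiv), THF, −78 °C; H2O quench at −78 °C, fast non-acidic work-up
Reagents that add atoms: none
Why: Base-induced anti elimination of HBr (dehydrohalogenation to an ynol ether) and deprotonation give the acetylide, which is protonated cold; the hindered silyl group should suppress O-to-C migration of silicon.

Step 9
Reactants: 10 (R)-1-(3-oxocyclobut-1-en-1-yl)tridecan-2-yl acetate; 18 (ethynyloxy)triisopropylsilane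
Product: 23 (R)-1-[3-hydroxy-5-(triisopropylsilyloxy)phenyl]tridecan-2-yl acetate, via vinylketene 19 (not isolated), via vinylcyclobutenone 20 (not isolated), via dienylketene 21 (not isolated), via cyclohexadienone 22 (not isolated)
Conditions: 18 (2 equiv), toluene (0.2 M), 80 °C, then 110 °C, argon
Reagents that add atoms: none
Why: Thermal 4π electrocyclic opening of cyclobutenone 10 gives vinylketene 19, whose ketene C=C adds the electron-rich siloxyalkyne 18 in a [2+2] cycloaddition to give the 4-alkenyl-3-siloxycyclobutenone 20; a second 4π opening gives dienylketene 21, 6π electrocyclization gives cyclohexadienone 22 and tautomerization gives phenol 23. The closest known reaction type is the Danheiser benzannulation of 3-alkylcyclobutenones with alkoxy- and siloxyalkynes to give resorcinol monoethers. The four-membered ring of 20 closes by [2+2] cycloaddition (ketene carbonyl carbon to the alkyne CH, ketene α-carbon to the siloxy carbon), and the six-membered ring closes by thermal disrotatory 6π electrocyclization between the ketene carbon and the terminal CH2 of the diene, which re-forms the bond broken in the first ring opening. No stereocentre is created in 23: the sp3 ring carbon of 20 forms without control and is erased on ring opening, and the (R) acetate-bearing carbon is remote and not involved. The step needs regioselectivity (siloxy carbon bonded to the ketene α-carbon, so that OH and OSi end up meta and the side chain meta to both), secured by the polarization of the ynol ether against the electrophilic ketene carbon, and chemoselectivity against acylation of 23 by ketene 19, secured by excess 18 and moderate dilution. Release of cyclobutenone ring strain and the gain of aromaticity should drive the cascade.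

Step 10
Reactants: 23 (R)-1-[3-hydroxy-5-(triisopropylsilyloxy)phenyl]tridecan-2-yl acetate
Product: 24 (R)-1-[3-methoxy-5-(triisopropylsilyloxy)phenyl]tridecan-2-yl acetate
Conditions: MeI, K2CO3, acetone, 25–40 °C
Reagents that add atoms: methyl iodide, CI
Why: Williamson O-methylation of the phenoxide (SN2 on methyl iodide) in an aprotic medium should leave the aryl silyl ether and the acetate untouched.

Step 11
Reactants: 24 (R)-1-[3-methoxy-5-(triisopropylsilyloxy)phenyl]tridecan-2-yl acetate
Product: 25 (R)-1-(3-hydroxy-5-methoxyphenyl)tridecan-2-yl acetate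
Conditions: Bu4NF, AcOH (1:1), THF, 0 °C
Reagents that add atoms: none
Why: Fluoride-induced cleavage of the aryl silyl ether, buffered with acetic acid so that the phenoxide is protonated at once, should free the phenol without hydrolysis or transfer of the acetate.

Step 12
Reactants: 25 (R)-1-(3-hydroxy-5-methoxyphenyl)tridecan-2-yl acetate
Product: 26 (R)-1-(5-methoxy-3,6-dioxocyclohexa-1,4-dien-1-yl)tridecan-2-yl acetate (target)
Conditions: (KSO3)2NO (2.5 equiv), KH2PO4 buffer (pH 6), H2O/acetone, 0 → 25 °C
Reagents that add atoms: Fremy's salt (dipotassium nitrosodisulfonate), [K+].[K+].[O]N(S(=O)(=O)[O-])S(=O)(=O)[O-]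
Why: Teuber oxidation, in which the phenoxyl radical is trapped by a second nitrosodisulfonate radical at the free para position (between OMe and the side chain) and loses imidodisulfonate, should give the para-quinone under near-neutral conditions that spare the β-acetoxy group.

**Compound list**

1 | (R)-epichlorohydrin [(R)-2-(chloromethyl)oxirane] | ClC[C@H]1CO1 | starting material
2 | decylmagnesium bromide | CCCCCCCCCC[Mg]Br | starting material
3 | (R)-1-chlorotridecan-2-ol | CCCCCCCCCCC[C@@H](O)CCl | intermediate
4 | (R)-1,2-epoxytridecane [(R)-2-undecyloxirane] | CCCCCCCCCCC[C@@H]1CO1 | intermediate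
5 | lithium acetylide–ethylenediamine complex | [Li]C#C.NCCN | starting material
6 | (R)-pentadec-1-yn-4-ol | CCCCCCCCCCC[C@@H](O)CC#C | intermediate
7 | (R)-pentadec-1-yn-4-yl acetate | CCCCCCCCCCC[C@H](CC#C)OC(C)=O | intermediate
8 | trichloroacetyl chloride | ClC(Cl)(Cl)C(Cl)=O | starting material
9 | (R)-1-(4,4-dichloro-3-oxocyclobut-1-en-1-yl)tridecan-2-yl acetate | CCCCCCCCCCC[C@H](CC1=CC(=O)C1(Cl)Cl)OC(C)=O | intermediate
10 | (R)-1-(3-oxocyclobut-1-en-1-yl)tridecan-2-yl acetate | CCCCCCCCCCC[C@H](CC1=CC(=O)C1)OC(C)=O | intermediate
11 | tetrahydrofuran | C1CCOC1 | starting material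
12 | triisopropylsilyl trifluoromethanesulfonate | CC(C)[Si](C(C)C)(C(C)C)OS(=O)(=O)C(F)(F)F | starting material
13 | lithium ethenolate | [Li]OC=C | intermediate
14 | triisopropyl(vinyloxy)silane | C=CO[Si](C(C)C)(C(C)C)C(C)C | intermediate
15 | (1,2-dibromoethoxy)triisopropylsilane | BrCC(Br)O[Si](C(C)C)(C(C)C)C(C)C | intermediate
16 | (Z)-(2-bromoethenyloxy)triisopropylsilane | Br/C=C\O[Si](C(C)C)(C(C)C)C(C)C | intermediate
17 | lithium (triisopropylsilyloxy)acetylide | [Li]C#CO[Si](C(C)C)(C(C)C)C(C)C | intermediate
18 | (ethynyloxy)triisopropylsilane | C#CO[Si](C(C)C)(C(C)C)C(C)C | intermediate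
19 | (R)-3-methylidene-1-oxohexadec-1-en-5-yl acetate (vinylketene) | CCCCCCCCCCC[C@H](CC(=C)C=C=O)OC(C)=O | intermediate
20 | (4R)-2-[4-oxo-2-(triisopropylsilyloxy)cyclobut-2-en-1-yl]pentadec-1-en-4-yl acetate (ring carbon unassigned) | CCCCCCCCCCC[C@H](CC(=C)C1C(=O)C=C1O[Si](C(C)C)(C(C)C)C(C)C)OC(C)=O | intermediate
21 | (3E,7R)-5-methylidene-1-oxo-3-(triisopropylsilyloxy)octadeca-1,3-dien-7-yl acetate (dienylketene) | CCCCCCCCCCC[C@H](CC(=C)/C=C(O[Si](C(C)C)(C(C)C)C(C)C)\C=C=O)OC(C)=O | intermediate
22 | (R)-1-[5-oxo-3-(triisopropylsilyloxy)cyclohexa-1,3-dien-1-yl]tridecan-2-yl acetate | CCCCCCCCCCC[C@H](CC1=CC(O[Si](C(C)C)(C(C)C)C(C)C)=CC(=O)C1)OC(C)=O | intermediate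
23 | (R)-1-[3-hydroxy-5-(triisopropylsilyloxy)phenyl]tridecan-2-yl acetate | CCCCCCCCCCC[C@H](Cc1cc(O)cc(O[Si](C(C)C)(C(C)C)C(C)C)c1)OC(C)=O | intermediate
24 | (R)-1-[3-methoxy-5-(triisopropylsilyloxy)phenyl]tridecan-2-yl acetate | CCCCCCCCCCC[C@H](Cc1cc(OC)cc(O[Si](C(C)C)(C(C)C)C(C)C)c1)OC(C)=O | intermediate
25 | (R)-1-(3-hydroxy-5-methoxyphenyl)tridecan-2-yl acetate | CCCCCCCCCCC[C@H](Cc1cc(O)cc(OC)c1)OC(C)=O | intermediate
26 | (R)-1-(5-methoxy-3,6-dioxocyclohexa-1,4-dien-1-yl)tridecan-2-yl acetate | CCCCCCCCCCC[C@H](CC1=CC(=O)C=C(OC)C1=O)OC(C)=O | target

**Totals**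
Total step count: 12. Longest linear sequence: 9 (steps 1–5 and 9–12); steps 6–8 form the three-step siloxyalkyne branch.

**Steps most likely to fail**

Step 7. Risk: during bromination, bromide may attack silicon so that the α-bromo ether collapses to an aldehyde and the silyl group is lost, or the dehydrobromination may stay incomplete. Fallback: it sets out from 12 and brings the halogen in with the carbonyl partner instead of halogenating the enol ether. Anhydrous chloroacetaldehyde is enol-silylated with 12 and Et3N in CH2Cl2 at 0 °C (soft enolization) to give (2-chloroethenyloxy)triisopropylsilane F1 as an E/Z mixture, so no α-halo ether is ever exposed to halide. Treatment of F1 with LiN(i-Pr)2 in THF at −78 °C would give 17 and, after cold protonation, 18, where the route is rejoined.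

Step 9. Risk: the phenol product may be acylated by the vinylketene, the cascade may stall at the vinylcyclobutenone, or a thermal 1,3-shift of silicon may turn the siloxyalkyne into a silylketene before it is trapped. Fallback: it sets out from 4 and uses a ready-made arene instead of building the ring. Commercial 3-bromo-5-methoxyphenol is silylated (i-Pr3SiCl, imidazole, DMF) to (3-bromo-5-methoxyphenoxy)triisopropylsilane F2, and magnesium in THF converts it into [3-methoxy-5-(triisopropylsilyloxy)phenyl]magnesium bromide F3. CuI-catalysed opening of epoxide 4 at its CH2 carbon gives (R)-1-[3-methoxy-5-(triisopropylsilyloxy)phenyl]tridecan-2-ol F4 with the carbinol configuration retained. Acetylation (Ac2O, pyridine, DMAP) gives 24, where the route is rejoined before steps 11 and 12.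

Step 5. Risk: the vinylogous β-acetoxy ketone may lose acetic acid through its dienolate under the amine-buffered conditions, the cyclobutenone may dimerize under base, or the ring may be over-reduced. Fallback: it sets out from 7 and avoids the dichloro compound and the zinc reduction altogether. The keteniminium salt generated from N,N-dimethylacetamide with Tf2O and 2,4,6-collidine in 1,2-dichloroethane at reflux undergoes [2+2] cycloaddition with alkyne 7, with the same regiochemistry as the ketene, to give N-[3-((R)-2-acetoxytridecyl)cyclobut-2-en-1-ylidene]-N-methylmethanaminium trifluoromethanesulfonate F5. Mild hydrolysis with aqueous NaHCO3 then gives cyclobutenone 10, where the route is rejoined.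

Further compounds
F1 | step 7 | (2-chloroethenyloxy)triisopropylsilane (E/Z mixture) | ClC=CO[Si](C(C)C)(C(C)C)C(C)C
F2 | step 9 | (3-bromo-5-methoxyphenoxy)triisopropylsilane | COc1cc(Br)cc(O[Si](C(C)C)(C(C)C)C(C)C)c1
F3 | step 9 | [3-methoxy-5-(triisopropylsilyloxy)phenyl]magnesium bromide | COc1cc([Mg]Br)cc(O[Si](C(C)C)(C(C)C)C(C)C)c1
F4 | step 9 | (R)-1-[3-methoxy-5-(triisopropylsilyloxy)phenyl]tridecan-2-ol | CCCCCCCCCCC[C@@H](O)Cc1cc(OC)cc(O[Si](C(C)C)(C(C)C)C(C)C)c1
F5 | step 5 | N-[3-((R)-2-acetoxytridecyl)cyclobut-2-en-1-ylidene]-N-methylmethanaminium trifluoromethanesulfonate | CCCCCCCCCCC[C@H](CC1=CC(=[N+](C)C)C1)OC(C)=O.[O-]S(=O)(=O)C(F)(F)F
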